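**Retrosynthetic overview**
- The tetralin carbocycle is cut at C1–C2 and C3–C4: ring D becomes an α-aryl o-quinodimethane (from a benzhydryl acetate with an ortho CH2SiMe3 group), and C2/C3 come from an (S,Z)-alkylidene dioxolanone made from L-malic acid.
- The strategy rests on this feature: C1 (bearing ring C), C2 (CH2OH), C3 (OH and CH2OH) and C4 (CH2), closed onto ring D through C4a/C8a, are ring D plus a four-carbon 2-oxybutanedioate unit.
- The benzhydryl C–C bond comes from a ring D aryllithium and a biaryl aldehyde; the ring B–ring C bond comes from a Suzuki coupling (both rings from 5-bromovanillin).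
- Oxolane: O1–C5 closure of a 2-substituted allyl unit; C2/C3 from an Evans syn aldol; C4 from face-selective epoxidation and opening with the ring A Grignard reagent.
- Ring order: oxolane first, tetralin carbocycle last; then LiAlH4 reduction and hydrogenolysis.

Key step: step 21

Remark: the SMILES is read as (2R,3R,4S) in the oxolane (ring B, CH2OH and the ring A benzyl group all cis, hydroxyl trans to them) and (1S,2S,3S) in the tetralin; compounds 1, 3, 4, 15, 21, 30 and 31 are taken as purchasable.

**Route**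

Step 1
Reactants: 1 5-bromovanillin (3-bromo-4-hydroxy-5-methoxybenzaldehyde)
Product: 2 4-(benzyloxy)-3-bromo-5-methoxybenzaldehyde
Conditions: BnBr, K2CO3, DMF, 60 °C
Reagents that add atoms: benzyl bromide, BrCc1ccccc1
Why: Williamson ether synthesis on the phenoxide, which leaves the aldehyde and the aryl bromide untouched.

Step 2
Reactants: 3 3-(benzyloxy)propanoic acid; 4 (R)-4-benzyloxazolidin-2-one
Product: 6 (R)-4-benzyl-3-[3-(benzyloxy)propanoyl]oxazolidin-2-one, via mixed pivalic anhydride 5 (not isolated)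
Conditions: PivCl, Et3N, THF, −20 °C; then LiCl, 4, −20 °C → rt
Reagents that add atoms: none
Why: N-acylation of the oxazolidinone through the mixed anhydride, which is attacked at the unhindered, non-pivaloyl carbonyl.

Step 3
Reactants: 6 (R)-4-benzyl-3-[3-(benzyloxy)propanoyl]oxazolidin-2-one; 2 4-(benzyloxy)-3-bromo-5-methoxybenzaldehyde
Product: 8 (R)-4-benzyl-3-[(2R,3R)-2-[(benzyloxy)methyl]-3-[4-(benzyloxy)-3-bromo-5-methoxyphenyl]-3-hydroxypropanoyl]oxazolidin-2-one, via boron enolate 7 (not isolated)
Conditions: Bu2BOTf, i-Pr2NEt, CH2Cl2, 0 °C; then 2, −78 → 0 °C; pH 7 buffer, MeOH, H2O2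
Reagents that add atoms: none
Why: Evans syn aldol; the (Z)-boron enolate reacts through a chair transition state on the face away from the auxiliary benzyl group, so the (R)-auxiliary should set both new centres as 2R,3R (syn), the relationship that becomes aryl/CH2OBn cis in the oxolane.

Step 4
Reactants: 8 the aldol adduct
Product: 9 methyl (2R,3R)-2-[(benzyloxy)methyl]-3-[4-(benzyloxy)-3-bromo-5-methoxyphenyl]-3-hydroxypropanoate
Conditions: MeMgBr, MeOH, CH2Cl2, 0 °C
Reagents that add atoms: methanol, CO
Why: transesterification with bromomagnesium methoxide at the exocyclic imide carbonyl, cold enough to avoid retro-aldol cleavage and α-epimerisation, with recovery of auxiliary 4.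

Step 5
Reactants: 9 the methyl ester
Product: 11 (1R,2R)-2-[(benzyloxy)methyl]-1-[4-(benzyloxy)-3-bromo-5-methoxyphenyl]-3-[(trimethylsilyl)methyl]but-3-en-1-ol, via bis(silylmethyl) carbinol 10 (not isolated)
Conditions: Me3SiCH2MgCl, CeCl3, THF, −78 °C → rt; then SiO2, CH2Cl2, rt
Reagents that add atoms: (trimethylsilyl)methylmagnesium chloride, C[Si](C)(C)C[Mg]Cl
Why: double addition of the weakly basic organocerium reagent to the ester, then Peterson elimination of one β-silyl alcohol unit, turns the ester carbon into the central carbon of a 2-substituted allylsilane without touching the α-stereocentre.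

Step 6
Reactants: 11 the hydroxy allylsilane
Product: 13 (2R,3R)-3-[(benzyloxy)methyl]-2-[4-(benzyloxy)-3-bromo-5-methoxyphenyl]-4-methylideneoxolane, via allylic bromide 12 (not isolated)
Conditions: NBS, CH2Cl2, −78 °C; then NaH, THF, 0 °C → rt
Reagents that add atoms: none
Why: electrophilic bromodesilylation of the allylsilane (SE2') gives the 2-substituted allyl bromide, and the secondary alkoxide then closes the oxolane by intramolecular Williamson etherification (5-exo-tet) at the primary carbon, so neither stereocentre is touched.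

Step 7
Reactants: 13 the 4-methylideneoxolane
Product: 14 (3R,6R,7R)-7-[(benzyloxy)methyl]-6-[4-(benzyloxy)-3-bromo-5-methoxyphenyl]-1,5-dioxaspiro[2.4]heptane (epoxide oxygen trans to the CH2OBn group)
Conditions: m-CPBA, NaHCO3, CH2Cl2, 0 °C
Reagents that add atoms: 3-chloroperoxybenzoic acid, OOC(=O)c1cccc(Cl)c1
Why: Prilezhaev epoxidation; the C2 aryl group and the C3 CH2OBn group lie on the same face of the ring, so oxygen should be delivered to the open opposite face, which sets the C4–O bond trans to the C3 substituent.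

Step 8
Reactants: 15 4-bromo-2-methoxyphenol
Product: 16 1-(benzyloxy)-4-bromo-2-methoxybenzene
Conditions: BnBr, K2CO3, DMF, 60 °C
Reagents that add atoms: benzyl bromide, BrCc1ccccc1
Why: Williamson ether synthesis on the phenoxide.

Step 9
Reactants: 14 the spiro-epoxide; 16 1-(benzyloxy)-4-bromo-2-methoxybenzene
Product: 18 (3S,4R,5R)-4-[(benzyloxy)methyl]-3-[4-(benzyloxy)-3-methoxybenzyl]-5-[4-(benzyloxy)-3-bromo-5-methoxyphenyl]oxolan-3-ol, via arylmagnesium bromide 17 (not isolated)
Conditions: 16, Mg, THF, 40 °C; then CuI (10 mol %), 14, THF, −30 → 0 °C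
Reagents that add atoms: none
Why: copper-catalysed SN2 opening of the epoxide by the aryl Grignard reagent at the unsubstituted CH2 carbon leaves the C–O bond at the quaternary centre intact, so the tertiary alcohol keeps the epoxide configuration and the new benzyl group is cis to CH2OBn.

Step 10
Reactants: 2 4-(benzyloxy)-3-bromo-5-methoxybenzaldehyde
Product: 19 4-(benzyloxy)-3-methoxy-5-(4,4,5,5-tetramethyl-1,3,2-dioxaborolan-2-yl)benzaldehyde
Conditions: B2pin2, PdCl2(dppf), KOAc, 1,4-dioxane, 90 °C
Reagents that add atoms: bis(pinacolato)diboron, CC1(C)OB(OC1(C)C)B1OC(C)(C)C(C)(C)O1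
Why: Miyaura borylation, which tolerates the aldehyde and, with acetate as base, avoids biaryl homocoupling.

Step 11
Reactants: 18 the bromo oxolanol; 19 the boronate aldehyde
Product: 20 4-(benzyloxy)-3-{2-(benzyloxy)-5-[(2R,3R,4S)-4-[4-(benzyloxy)-3-methoxybenzyl]-3-[(benzyloxy)methyl]-4-hydroxyoxolan-2-yl]-3-methoxyphenyl}-5-methoxybenzaldehyde
Conditions: Pd(OAc)2, SPhos, K3PO4, toluene/H2O, 90 °C
Reagents that add atoms: none
Why: Suzuki–Miyaura coupling; the bulky dialkylbiarylphosphine allows the union of two ortho-benzyloxy partners, and the free tertiary alcohol and the aldehyde are inert.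

Step 12
Reactants: 21 4-(benzyloxy)-3-methoxybenzaldehyde
Product: 22 4-(benzyloxy)-2-bromo-5-methoxybenzaldehyde
Conditions: Br2, NaOAc, AcOH, rt
Reagents that add atoms: bromine, BrBr
Why: electrophilic aromatic bromination para to the methoxy group (the position para to the benzyloxy group carries the formyl group), with acetate buffering the HBr.

Step 13
Reactants: 22 the bromo aldehyde
Product: 23 [4-(benzyloxy)-2-bromo-5-methoxyphenyl]methanol
Conditions: NaBH4, MeOH/THF, 0 °C
Reagents that add atoms: none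
Why: borohydride reduction of the aldehyde, chemoselective in the presence of the aryl bromide and the benzyl ether.

Step 14
Reactants: 23 the benzylic alcohol
Product: 24 1-(benzyloxy)-5-bromo-4-(bromomethyl)-2-methoxybenzene
Conditions: PBr3, CH2Cl2, 0 °C
Reagents that add atoms: phosphorus tribromide, BrP(Br)Br
Why: conversion of the electron-rich benzylic alcohol into the bromide through the phosphite ester (SN2).

Step 15
Reactants: 24 the benzylic bromide
Product: 26 1-(benzyloxy)-5-bromo-2-methoxy-4-[(trimethylsilyl)methyl]benzene, via benzylmagnesium bromide 25 (not isolated)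
Conditions: Mg, Me3SiCl, THF, 0 °C (slow addition of 24)
Reagents that add atoms: chlorotrimethylsilane, C[Si](C)(C)Cl
Why: Barbier-type silylation; magnesium inserts into the benzylic C–Br bond much faster than into the aryl C–Br bond, and trapping in situ by Me3SiCl limits Wurtz coupling.

Step 16
Reactants: 20 the biaryl aldehyde; 26 the ring D aryl bromide
Product: 28 benzhydrol of 20 with the 5-(benzyloxy)-4-methoxy-2-[(trimethylsilyl)methyl]phenyl group on the carbinol carbon (both carbinol epimers), via aryllithium 27 (not isolated)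
Conditions: 26 (2.3 equiv), n-BuLi, THF, −78 °C; then 20, −78 → −40 °C; aq NH4Cl
Reagents that add atoms: none
Why: bromine–lithium exchange and 1,2-addition to the aldehyde, one equivalent of aryllithium being spent on the tertiary hydroxyl; the new carbinol centre forms as both epimers, which does not matter because it becomes sp2 in the quinodimethane.

Step 17
Reactants: 28 the benzhydrol
Product: 29 the benzhydryl acetate (both epimers), tertiary hydroxyl free
Conditions: Ac2O (1.3 equiv), Et3N, DMAP (cat.), CH2Cl2, 0 °C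
Reagents that add atoms: acetic anhydride, CC(=O)OC(C)=O
Why: DMAP-catalysed acylation of the secondary alcohol, the hindered tertiary alcohol reacting far more slowly at 0 °C; the ionisable acetate should be used without chromatography.

Step 18
Reactants: 30 L-malic acid; 31 pivalaldehyde
Product: 32 2-[(2S,4S)-2-tert-butyl-5-oxo-1,3-dioxolan-4-yl]acetic acid (cis)
Conditions: p-TsOH (cat.), H2SO4 (cat.), pentane, reflux, water separator
Reagents that add atoms: none
Why: acid-catalysed acetalisation of the α-hydroxy acid unit under thermodynamic control, which favours the cis dioxolanone and is purified by crystallisation.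

Step 19
Reactants: 32 the dioxolanone acid
Product: 33 methyl 2-[(2S,4S)-2-tert-butyl-5-oxo-1,3-dioxolan-4-yl]acetate
Conditions: MeI, KHCO3, DMF, rt
Reagents that add atoms: iodomethane, CI
Why: O-alkylation of the carboxylate (SN2) under conditions too mild to open the dioxolanone.

Step 20
Reactants: 33 the methyl ester
Product: 35 methyl (2Z)-2-[(2S)-2-tert-butyl-5-oxo-1,3-dioxolan-4-ylidene]acetate, via ring bromide 34 (not isolated)
Conditions: NBS, AIBN (cat.), PhCF3, 80 °C; then Et3N, CH2Cl2, 0 °C
Reagents that add atoms: none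
Why: Wohl–Ziegler bromination at the captodative ring C–H next to the lactone carbonyl, then E2 loss of HBr, should give the exocyclic alkene with the ester cis to the ring oxygen (Z), the acetal centre being untouched.

Step 21
Reactants: 29 the benzhydryl acetate; 35 the (S,Z)-alkylidene dioxolanone
Product: 37 spiro-dioxolanone tetralin cycloadduct (ring C at C1 cis to the lactone carbonyl carbon at C3; methyl ester at C2 trans to ring C and cis to the spiro oxygen), via o-quinodimethane 36 (not isolated)
Conditions: CsF (3 equiv), 35 (3 equiv), MeCN/CH2Cl2, 0 °C → rt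
Reagents that add atoms: none
Why: Fluoride attacks silicon and acetate leaves in a 1,4-elimination that gives the (E)-α-aryl o-quinodimethane 36, which is trapped at once by 35 in a concerted, asynchronous [4+2] cycloaddition (fluoride-induced o-quinodimethane Diels–Alder reaction); the six-membered carbocycle closes in this cycloaddition, C3–C4 and C1–C2 forming together while ring D regains aromaticity. The unsubstituted CH2 terminus (largest HOMO coefficient) should bond to the oxygen-bearing ring carbon of 35, which is the β-carbon of the exocyclic ester and the site attacked by nucleophiles in alkoxyfumarates, so the aryl-bearing terminus bonds to the ester-bearing CH. C3 is set by attack on the face of the planar dioxolanone anti to the tert-butyl group, C2 follows from the Z geometry through suprafacial addition (ester cis to the ring oxygen), and C1 is set by the orientation that places the lactone carbonyl, not the ester, under ring D, with ring C outside on the diene. The step therefore needs regio-, face and orientation selectivity: the first two are secured by the push–pull polarisation of 35 and by the acetal, whereas the orientation rests only on secondary overlap of the lactone carbonyl with the electron-rich diene and is the open point of the route.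

Step 22
Reactants: 37 the cycloadduct
Product: 38 pentabenzyl ether of the target (tetralin 1S,2S,3S with 3-OH and 2,3-bis(hydroxymethyl); oxolane 2R,3R,4S)
Conditions: LiAlH4, THF, 0 °C → rt; aq NaOH work-up
Reagents that add atoms: none
Why: hydride reduction of the methyl ester and of the dioxolanone (lactone carbonyl to CH2OH, with release of the tertiary alcohol and of pivalaldehyde, itself reduced) without touching any stereocentre or benzyl ether.

Step 23
Reactants: 38 the pentabenzyl ether
Product: 39 CNP0344108.1 (target)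
Conditions: H2 (1 atm), Pd/C (10 % Pd), EtOAc/MeOH, rt
Reagents that add atoms: none
Why: catalytic hydrogenolysis of the four aryl benzyl ethers and the one alkyl benzyl ether under neutral, mild conditions that should spare the benzylic C–O bond of the oxolane.

**Compound list**

1 | 5-bromovanillin | COc1cc(C=O)cc(Br)c1O | starting material
2 | 4-(benzyloxy)-3-bromo-5-methoxybenzaldehyde | COc1cc(C=O)cc(Br)c1OCc1ccccc1 | intermediate
3 | 3-(benzyloxy)propanoic acid | OC(=O)CCOCc1ccccc1 | starting material
4 | (R)-4-benzyloxazolidin-2-one | O=C1N[C@H](Cc2ccccc2)CO1 | starting material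
5 | 3-(benzyloxy)propanoic pivalic anhydride | CC(C)(C)C(=O)OC(=O)CCOCc1ccccc1 | intermediate
6 | (R)-4-benzyl-3-[3-(benzyloxy)propanoyl]oxazolidin-2-one | O=C(CCOCc1ccccc1)N1[C@H](Cc2ccccc2)COC1=O | intermediate
7 | (Z)-dibutylboron enolate of 6 | CCCCB(CCCC)O/C(=C\COCc1ccccc1)N1[C@H](Cc2ccccc2)COC1=O | intermediate
8 | (R)-4-benzyl-3-[(2R,3R)-2-[(benzyloxy)methyl]-3-[4-(benzyloxy)-3-bromo-5-methoxyphenyl]-3-hydroxypropanoyl]oxazolidin-2-one | O=C([C@H](COCc1ccccc1)[C@@H](O)c1cc(OC)c(OCc2ccccc2)c(Br)c1)N1[C@H](Cc2ccccc2)COC1=O | intermediate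
9 | methyl (2R,3R)-2-[(benzyloxy)methyl]-3-[4-(benzyloxy)-3-bromo-5-methoxyphenyl]-3-hydroxypropanoate | COC(=O)[C@H](COCc1ccccc1)[C@@H](O)c1cc(OC)c(OCc2ccccc2)c(Br)c1 | intermediate
10 | (1R,2R)-2-[(benzyloxy)methyl]-1-[4-(benzyloxy)-3-bromo-5-methoxyphenyl]-4-(trimethylsilyl)-3-[(trimethylsilyl)methyl]butane-1,3-diol | C[Si](C)(C)CC(O)(C[Si](C)(C)C)[C@H](COCc1ccccc1)[C@@H](O)c1cc(OC)c(OCc2ccccc2)c(Br)c1 | intermediate
11 | (1R,2R)-2-[(benzyloxy)methyl]-1-[4-(benzyloxy)-3-bromo-5-methoxyphenyl]-3-[(trimethylsilyl)methyl]but-3-en-1-ol | C=C(C[Si](C)(C)C)[C@H](COCc1ccccc1)[C@@H](O)c1cc(OC)c(OCc2ccccc2)c(Br)c1 | intermediate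
12 | (1R,2R)-2-[(benzyloxy)methyl]-1-[4-(benzyloxy)-3-bromo-5-methoxyphenyl]-3-(bromomethyl)but-3-en-1-ol | C=C(CBr)[C@H](COCc1ccccc1)[C@@H](O)c1cc(OC)c(OCc2ccccc2)c(Br)c1 | intermediate
13 | (2R,3R)-3-[(benzyloxy)methyl]-2-[4-(benzyloxy)-3-bromo-5-methoxyphenyl]-4-methylideneoxolane | C=C1CO[C@@H](c2cc(OC)c(OCc3ccccc3)c(Br)c2)[C@H]1COCc1ccccc1 | intermediate
14 | (3R,6R,7R)-7-[(benzyloxy)methyl]-6-[4-(benzyloxy)-3-bromo-5-methoxyphenyl]-1,5-dioxaspiro[2.4]heptane | C1O[C@@]12CO[C@@H](c3cc(OC)c(OCc4ccccc4)c(Br)c3)[C@H]2COCc1ccccc1 | intermediate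
15 | 4-bromo-2-methoxyphenol | COc1cc(Br)ccc1O | starting material
16 | 1-(benzyloxy)-4-bromo-2-methoxybenzene | COc1cc(Br)ccc1OCc1ccccc1 | intermediate
17 | [4-(benzyloxy)-3-methoxyphenyl]magnesium bromide | COc1cc([Mg]Br)ccc1OCc1ccccc1 | intermediate
18 | (3S,4R,5R)-4-[(benzyloxy)methyl]-3-[4-(benzyloxy)-3-methoxybenzyl]-5-[4-(benzyloxy)-3-bromo-5-methoxyphenyl]oxolan-3-ol | COc1cc(C[C@@]2(O)CO[C@@H](c3cc(OC)c(OCc7ccccc7)c(Br)c3)[C@H]2COCc7ccccc7)ccc1OCc7ccccc7 | intermediate
19 | 4-(benzyloxy)-3-methoxy-5-(4,4,5,5-tetramethyl-1,3,2-dioxaborolan-2-yl)benzaldehyde | COc1cc(C=O)cc(B2OC(C)(C)C(C)(C)O2)c1OCc1ccccc1 | intermediate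
20 | biaryl aldehyde: 4-(benzyloxy)-3-{2-(benzyloxy)-5-[(2R,3R,4S)-4-[4-(benzyloxy)-3-methoxybenzyl]-3-[(benzyloxy)methyl]-4-hydroxyoxolan-2-yl]-3-methoxyphenyl}-5-methoxybenzaldehyde | COc1cc(C[C@@]2(O)CO[C@@H](c3cc(OC)c(OCc7ccccc7)c(-c4cc(C=O)cc(OC)c4OCc7ccccc7)c3)[C@H]2COCc7ccccc7)ccc1OCc7ccccc7 | intermediate
21 | 4-(benzyloxy)-3-methoxybenzaldehyde | COc1cc(C=O)ccc1OCc1ccccc1 | starting material
22 | 4-(benzyloxy)-2-bromo-5-methoxybenzaldehyde | COc1cc(C=O)c(Br)cc1OCc1ccccc1 | intermediate
23 | [4-(benzyloxy)-2-bromo-5-methoxyphenyl]methanol | COc1cc(CO)c(Br)cc1OCc1ccccc1 | intermediate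
24 | 1-(benzyloxy)-5-bromo-4-(bromomethyl)-2-methoxybenzene | COc1cc(CBr)c(Br)cc1OCc1ccccc1 | intermediate
25 | [4-(benzyloxy)-2-bromo-5-methoxybenzyl]magnesium bromide | COc1cc(C[Mg]Br)c(Br)cc1OCc1ccccc1 | intermediate
26 | 1-(benzyloxy)-5-bromo-2-methoxy-4-[(trimethylsilyl)methyl]benzene | COc1cc(C[Si](C)(C)C)c(Br)cc1OCc1ccccc1 | intermediate
27 | {5-(benzyloxy)-4-methoxy-2-[(trimethylsilyl)methyl]phenyl}lithium | COc1cc(C[Si](C)(C)C)c([Li])cc1OCc1ccccc1 | intermediate
28 | benzhydrol: carbinol carbon bearing ring C of 20 and the 5-(benzyloxy)-4-methoxy-2-[(trimethylsilyl)methyl]phenyl group, both epimers | COc1cc(C[C@@]2(O)CO[C@@H](c3cc(OC)c(OCc7ccccc7)c(-c4cc(C(O)c6cc(OCc7ccccc7)c(OC)cc6C[Si](C)(C)C)cc(OC)c4OCc7ccccc7)c3)[C@H]2COCc7ccccc7)ccc1OCc7ccccc7 | intermediate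
29 | benzhydryl acetate of 28, both epimers | COc1cc(C[C@@]2(O)CO[C@@H](c3cc(OC)c(OCc7ccccc7)c(-c4cc(C(OC(C)=O)c6cc(OCc7ccccc7)c(OC)cc6C[Si](C)(C)C)cc(OC)c4OCc7ccccc7)c3)[C@H]2COCc7ccccc7)ccc1OCc7ccccc7 | intermediate
30 | L-malic acid | O[C@@H](CC(=O)O)C(=O)O | starting material
31 | pivalaldehyde | CC(C)(C)C=O | starting material
32 | 2-[(2S,4S)-2-tert-butyl-5-oxo-1,3-dioxolan-4-yl]acetic acid | O=C1O[C@@H](C(C)(C)C)O[C@H]1CC(=O)O | intermediate
33 | methyl 2-[(2S,4S)-2-tert-butyl-5-oxo-1,3-dioxolan-4-yl]acetate | O=C1O[C@@H](C(C)(C)C)O[C@H]1CC(=O)OC | intermediate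
34 | methyl 2-[(2R)-4-bromo-2-tert-butyl-5-oxo-1,3-dioxolan-4-yl]acetate (Br trans to tert-butyl) | O=C1O[C@@H](C(C)(C)C)O[C@@]1(Br)CC(=O)OC | intermediate
35 | methyl (2Z)-2-[(2S)-2-tert-butyl-5-oxo-1,3-dioxolan-4-ylidene]acetate | O=C1O[C@@H](C(C)(C)C)O/C1=C\C(=O)OC | intermediate
36 | (E)-α-aryl o-quinodimethane from 29 (ring C outside) | COc1cc(C[C@@]2(O)CO[C@@H](c3cc(OC)c(OCc7ccccc7)c(-c4cc(/C=C6\C=C(OCc7ccccc7)C(OC)=CC6=C)cc(OC)c4OCc7ccccc7)c3)[C@H]2COCc7ccccc7)ccc1OCc7ccccc7 | intermediate
37 | spiro-dioxolanone tetralin cycloadduct | COc1cc(C[C@@]2(O)CO[C@@H](c3cc(OC)c(OCc7ccccc7)c(-c4cc([C@H]5c6cc(OCc7ccccc7)c(OC)cc6C[C@@]8(C(=O)O[C@@H](C(C)(C)C)O8)[C@@H]5C(=O)OC)cc(OC)c4OCc7ccccc7)c3)[C@H]2COCc7ccccc7)ccc1OCc7ccccc7 | intermediate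
38 | pentabenzyl ether of the target | COc1cc(C[C@@]2(O)CO[C@@H](c3cc(OC)c(OCc7ccccc7)c(-c4cc([C@H]5c6cc(OCc7ccccc7)c(OC)cc6C[C@@](O)(CO)[C@@H]5CO)cc(OC)c4OCc7ccccc7)c3)[C@H]2COCc7ccccc7)ccc1OCc7ccccc7 | intermediate
39 | CNP0344108.1 | COc1cc(C[C@@]2(O)CO[C@@H](c3cc(OC)c(O)c(-c4cc([C@H]5c6cc(O)c(OC)cc6C[C@@](O)(CO)[C@@H]5CO)cc(OC)c4O)c3)[C@H]2CO)ccc1O | target

**Step count**
Total steps: 23. Longest linear sequence: 13 steps (1 → 2 → 8 → 9 → 11 → 13 → 14 → 18 → 20 → 28 → 29 → 37 → 38 → 39).

**Steps most likely to fail**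

Step 21. The dienophile may add in the other orientation, with the ester and the ring oxygen under ring D and the lactone carbonyl pointing away. Exocyclic alkylidene dioxolanones tend to add this way to other dienes, and the ester next to the aryl-bearing terminus also favours it. This would invert C1 relative to C2 and C3, and C1 cannot be corrected afterwards. The fallback sets out from 29 and takes the relative configuration from the ordinary endo addition of a cis-diester followed by a thermodynamic epimerisation. Compound 29 is treated with CsF in the presence of dimethyl (E)-2-(benzyloxy)but-2-enedioate F1 (ester groups cis; from dimethyl acetylenedicarboxylate and benzyl alcohol). Both ester groups should go under ring D and the benzyloxy group outside, which gives the all-cis adduct F2 together with its diastereomer of mirror-image tetralin configuration F3. The two are separated by chromatography, which is possible because the oxolane half is a single enantiomer. DBU in toluene then epimerises C2 of F2 to the trans,trans diester F4, and LiAlH4 reduces it to the hexabenzyl ether F5. Hydrogenolysis as in step 23 also cleaves the tertiary benzyl ether, so the fallback comes back to the route at 39.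

Step 6. Electrophilic bromine may be consumed by the electron-rich arene, or the bromonium ion may be intercepted by the hydroxyl group before silicon is lost, so the allyl bromide is not formed cleanly. The fallback sets out from 11 and replaces halodesilylation by oxidation. Buffered m-CPBA converts the allylsilane into the epoxysilane F6, and TBAF triggers its Peterson-type fragmentation to the 2-methylidene-1,4-diol F7. NaH and N-tosylimidazole then sulfonylate the primary allylic hydroxyl, and the secondary alkoxide closes the ring in the same flask, which returns the route to 13.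

Step 23. Hydrogenolysis may also cleave the benzylic C–O bond of the oxolane, or it may stall at the hindered benzyl ethers flanking the biaryl axis. The fallback sets out from 38 and removes the benzyl groups by single-electron reduction with lithium naphthalenide in THF at −25 °C instead of by catalysis. The phenoxides formed first make rings A to D too electron-rich to accept an electron, so the oxolane C–O bond should survive, and the fallback comes back to the route at 39 without any new intermediate.

**Further compounds**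

F1 | step 21 | dimethyl (E)-2-(benzyloxy)but-2-enedioate | COC(=O)/C=C(/OCc1ccccc1)C(=O)OC
F2 | step 21 | all-cis diester adduct (ring C, C2 ester and C3 ester cis; C3 benzyloxy trans to ring C) | COc1cc(C[C@@]2(O)CO[C@@H](c3cc(OC)c(OCc7ccccc7)c(-c4cc([C@H]5c6cc(OCc7ccccc7)c(OC)cc6C[C@@](OCc7ccccc7)(C(=O)OC)[C@H]5C(=O)OC)cc(OC)c4OCc7ccccc7)c3)[C@H]2COCc7ccccc7)ccc1OCc7ccccc7
F3 | step 21 | diastereomer of F2 with mirror-image tetralin configuration | COc1cc(C[C@@]2(O)CO[C@@H](c3cc(OC)c(OCc7ccccc7)c(-c4cc([C@@H]5c6cc(OCc7ccccc7)c(OC)cc6C[C@](OCc7ccccc7)(C(=O)OC)[C@@H]5C(=O)OC)cc(OC)c4OCc7ccccc7)c3)[C@H]2COCc7ccccc7)ccc1OCc7ccccc7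
F4 | step 21 | C2-epimerised trans,trans diester | COc1cc(C[C@@]2(O)CO[C@@H](c3cc(OC)c(OCc7ccccc7)c(-c4cc([C@H]5c6cc(OCc7ccccc7)c(OC)cc6C[C@@](OCc7ccccc7)(C(=O)OC)[C@@H]5C(=O)OC)cc(OC)c4OCc7ccccc7)c3)[C@H]2COCc7ccccc7)ccc1OCc7ccccc7
F5 | step 21 | hexabenzyl ether of the target (tertiary tetralin hydroxyl benzylated) | COc1cc(C[C@@]2(O)CO[C@@H](c3cc(OC)c(OCc7ccccc7)c(-c4cc([C@H]5c6cc(OCc7ccccc7)c(OC)cc6C[C@@](OCc7ccccc7)(CO)[C@@H]5CO)cc(OC)c4OCc7ccccc7)c3)[C@H]2COCc7ccccc7)ccc1OCc7ccccc7
F6 | step 6 | epoxysilane of 11 (both epoxide epimers) | C[Si](C)(C)CC1(CO1)[C@H](COCc2ccccc2)[C@@H](O)c2cc(OC)c(OCc3ccccc3)c(Br)c2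
F7 | step 6 | (1R,2R)-2-[(benzyloxy)methyl]-1-[4-(benzyloxy)-3-bromo-5-methoxyphenyl]-3-methylidenebutane-1,4-diol | C=C(CO)[C@H](COCc1ccccc1)[C@@H](O)c1cc(OC)c(OCc2ccccc2)c(Br)c1
F0 | step 23 | none | none
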